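**Retrosynthetic overview**

1. The target (27) ⇒ Z-alkene 25 (Wittig reaction at the central CH2–CH2 link, then diimide) ⇒ left-half aldehyde 8 + right-half phosphonium salt 23.
2. Left half: one epoxonium cascade on the acyclic bis-epoxide 3 (two steps from farnesol) forms the O–CMe2 bond of the oxepane, then the C–C bond of the cyclohexane, then a temporary cyclic carbonate that fixes the tertiary C–O bond (three rings, four new stereocentres).
3. Enabling feature: the 1,5-spaced trisubstituted epoxides C6–C7 and C10–C11 (farnesane numbering), whose tertiary carbons C7 and C11 steer each opening endo, the E C2=C3 alkene placed for a six-membered closure onto C7, and the C1 carbonate oxygen placed to trap C3; in the target this is the CMe2–O–CH oxepane trans-fused to the cyclohexane that carries the equatorial tertiary OH.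
4. Right half: cis-decalin by an enantioselective Diels–Alder reaction of 2-silyloxydiene 12 with 4,4-dimethylcyclohexenone 13 (cyclohexene ring built onto the cyclohexanone); the enol ether becomes the C(Me)=CH unit, the ketone the tertiary carbinol.
5. Ring order: oxepane → cyclohexane → carbonate (one operation; the carbonate is opened again in step 4); separately the cyclohexene onto ring B; then fragment union.

Key step: step 3

Remark: the L-fructose-type Shi ketone (enantiomer of the usual D-fructose-derived catalyst), aldehyde 9 and enone 13 are taken as commercial.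
Remark: the facial sense of the oxazaborolidinium catalyst on enone 13 is assigned by analogy with 2-cyclohexenone; the (S)-catalyst is assumed to give 14, and its antipode would be used if the sense is reversed.

**Route**

Step 1
Reactants: 1 (2E,6E)-farnesol
Product: 2 (2E,6E)-farnesyl tert-butyl carbonate
Conditions: n-BuLi, THF, −78 °C; Boc2O, −78 → 0 °C
Reagents that add atoms: di-tert-butyl dicarbonate CC(C)(C)OC(=O)OC(=O)OC(C)(C)C
Why: O-acylation of the lithium alkoxide with Boc2O (carbonate formation) should install the group that later ends the cascade, with no stereocentre formed and the E,E geometry untouched.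

Step 2
Reactants: 2 (2E,6E)-farnesyl tert-butyl carbonate
Product: 3 tert-butyl (2E,6S,7S,10S)-6,7:10,11-diepoxyfarnesyl carbonate
Conditions: L-fructose-derived Shi ketone (30 mol %), Oxone, K2CO3, Bu4NHSO4, MeCN/DMM/aq. borate buffer, 0 °C
Reagents that add atoms: potassium peroxymonosulfate (Oxone) [K+].[O-]S(=O)(=O)OO
Why: Shi asymmetric epoxidation should oxidise the two distal trisubstituted alkenes and spare the C2=C3 alkene, which is deactivated by the allylic carbonate, the chiral dioxirane setting C6, C7 and C10 under catalyst control (the L-series ketone gives the S,S/S epoxides).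

Step 3
Reactants: 3 tert-butyl (2E,6S,7S,10S)-6,7:10,11-diepoxyfarnesyl carbonate
Product: 5 TBS-protected tricyclic carbonate (2R,3S,6S,7S,10S), via bicyclic epoxonium triflate 4 (not isolated)
Conditions: TBSOTf (1.3 equiv), 2,6-di-tert-butyl-4-methylpyridine, CH2Cl2 (high dilution), −78 → −40 °C; aq. NaHCO3
Reagents that add atoms: tert-butyldimethylsilyl triflate CC(C)(C)[Si](C)(C)OS(=O)(=O)C(F)(F)F
Why: TBSOTf silylates the terminal epoxide, the C6–C7 epoxide oxygen attacks its tertiary carbon C11 (this makes the O–CMe2 bond and leaves OTBS on C10) to give epoxonium ion 4, which is opened at its tertiary carbon C7 by the C2=C3 alkene, and the C3 cation is captured by the carbonate carbonyl oxygen with loss of 2-methylpropene. The closest known reaction type is the silyl-triflate-promoted tandem oxa-/carbacyclization of 1,5-diepoxides bearing an alkene, joined to the acyloxy- or carbonate-terminated cationic cyclization of farnesyl esters. Ring closures: oxepane by endo attack at C11 followed by endo opening of the bicyclo[4.1.0] epoxonium (net 7-endo), cyclohexane by 6-endo-trig attack of the alkene through a chair, cyclic carbonate by 6-exo capture of the tertiary cation. C10 and C6 keep the configuration set in step 2 because their C–O bonds are not broken, C7 is set by backside (invertive) opening of the epoxonium, and C2 and C3 by anti addition across the E alkene in the chair, which puts CH2O and the new C3–O bond equatorial and both methyl groups axial (trans ring fusion). The step needs tertiary-carbon regioselectivity at both epoxides and C–C bond formation ahead of elimination or hydride shift; the cation-stabilising methyl groups at C7 and C11, the low temperature and the hindered non-nucleophilic base should secure this. If the internal epoxide is activated first, direct carbocyclization followed by attack of the C6 silyl ether oxygen on the terminal epoxide should lead to the same product 5.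

Step 4
Reactants: 5 TBS-protected tricyclic carbonate
Product: 6 TBS-protected bicyclic diol (primary CH2OH, tertiary OH)
Conditions: K2CO3 (cat.), MeOH, 40 °C
Reagents that add atoms: none
Why: Base-catalysed transesterification (methanolysis) of the cyclic carbonate should free both hydroxyl groups without touching the hindered TBS ether or any stereocentre.

Step 5
Reactants: 6 TBS-protected bicyclic diol
Product: 7 β-hydroxy aldehyde
Conditions: Dess–Martin periodinane, NaHCO3, CH2Cl2, 0 °C → rt
Reagents that add atoms: none
Why: Dess–Martin oxidation acts only on the primary alcohol (the tertiary alcohol cannot be oxidised) under near-neutral conditions that should avoid retro-aldol cleavage and epimerisation of the axial α-hydrogen.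

Step 6
Reactants: 7 β-hydroxy aldehyde
Product: 8 left-half aldehyde (10-OTBS, 3-OTMS)
Conditions: N-(trimethylsilyl)imidazole, CH2Cl2, rt
Reagents that add atoms: N-(trimethylsilyl)imidazole C[Si](C)(C)n1ccnc1
Why: Neutral silyl transfer to the tertiary alcohol masks the aldolate position before the basic Wittig step without enolising the aldehyde.

Step 7
Reactants: 9 3-[(tert-butyldimethylsilyl)oxy]propanal
Product: 10 5-[(tert-butyldimethylsilyl)oxy]pent-1-en-3-ol (racemic)
Conditions: CH2=CHMgBr, THF, −78 °C; aq. NH4Cl
Reagents that add atoms: vinylmagnesium bromide C=C[Mg]Br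
Why: Grignard 1,2-addition to the aldehyde gives the allylic alcohol, whose carbinol centre is removed in the next step.

Step 8
Reactants: 10 5-[(tert-butyldimethylsilyl)oxy]pent-1-en-3-ol
Product: 11 5-[(tert-butyldimethylsilyl)oxy]pent-1-en-3-one
Conditions: Dess–Martin periodinane, NaHCO3, CH2Cl2, 0 °C
Reagents that add atoms: none
Why: Dess–Martin oxidation of the allylic alcohol gives the vinyl ketone under conditions mild enough to avoid polymerisation and β-elimination of the silyloxy group.

Step 9
Reactants: 11 5-[(tert-butyldimethylsilyl)oxy]pent-1-en-3-one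
Product: 12 (Z)-5-(tert-butyldimethylsilyloxy)-3-(triethylsilyloxy)penta-1,3-diene
Conditions: TESOTf, Et3N, Et2O, 0 °C
Reagents that add atoms: triethylsilyl triflate CC[Si](CC)(CC)OS(=O)(=O)C(F)(F)F
Why: Soft enolisation (silyl triflate/amine) can occur only at the α′-CH2 and should give the Z silyl dienol ether (allylic strain), the only isomer able to react through an s-cis conformation.

Step 10
Reactants: 12 (Z)-silyloxydiene; 13 4,4-dimethylcyclohex-2-en-1-one
Product: 14 (4aR,5R,8aS)-5-[(tert-butyldimethylsilyloxy)methyl]-4,4-dimethyl-6-(triethylsilyloxy)-3,4,4a,5,8,8a-hexahydronaphthalen-1(2H)-one (cis-fused; H-4a, H-5 and H-8a all cis)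
Conditions: (S)-B-(o-tolyl)-diphenylprolinol-derived oxazaborolidine activated with AlBr3 (20 mol %), CH2Cl2, −78 → −40 °C
Reagents that add atoms: none
Why: Lewis-acid-catalysed Diels–Alder reaction of a 2-silyloxydiene with a cyclic enone (cationic oxazaborolidine catalysis): the silyloxy group directs the substituted diene terminus to the enone β-carbon, the endo transition state with the outside CH2OTBS group gives the cis fusion with H-4a, H-5 and H-8a cis, and the catalyst should select the enone face and thus the absolute configuration.

Step 11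
Reactants: 14 Diels–Alder adduct
Product: 15 exocyclic methylene compound (C1=CH2)
Conditions: Ph3PCH3Br, KHMDS, toluene/THF, 0 °C → rt
Reagents that add atoms: methyltriphenylphosphonium bromide C[P+](c1ccccc1)(c1ccccc1)c1ccccc1.[Br-]
Why: Wittig methylenation of the ketone with the salt-free, weakly basic ylide should leave the epimerisable C8a and the silyl enol ether untouched.

Step 12
Reactants: 15 exocyclic methylene compound
Product: 17 enol triflate, via lithium enolate 16 (not isolated)
Conditions: MeLi, THF, 0 °C; then PhNTf2, −78 °C → rt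
Reagents that add atoms: methyllithium [Li]C (lithium of 16); N-phenylbis(trifluoromethanesulfonimide) O=S(=O)(N(c1ccccc1)S(=O)(=O)C(F)(F)F)C(F)(F)F
Why: Cleavage of the silyl enol ether with MeLi gives the regiodefined lithium enolate without equilibration (C5 is not epimerised), and O-sulfonylation fixes the C6=C7 double bond as the enol triflate.

Step 13
Reactants: 17 enol triflate
Product: 18 spiro-epoxide (epoxide oxygen cis to H-8a)
Conditions: mCPBA, NaHCO3, CH2Cl2, 0 °C
Reagents that add atoms: 3-chloroperoxybenzoic acid OOC(=O)c1cccc(Cl)c1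
Why: Prilezhaev epoxidation should act only on the electron-rich exocyclic alkene (the enol triflate is inert), the peracid approaching from the face of H-8a, away from C8 and the axial C5 substituent, so that oxygen ends cis to H-8a.

Step 14
Reactants: 18 spiro-epoxide
Product: 19 methyl-substituted cyclohexene epoxide
Conditions: Pd(dppf)Cl2 (5 mol %), trimethylboroxine, K2CO3, dioxane/H2O, 80 °C
Reagents that add atoms: trimethylboroxine CB1OB(C)OB(C)O1
Why: Suzuki–Miyaura methylation of the enol triflate should give the trisubstituted C(Me)=CH alkene regiospecifically, with the hindered epoxide surviving the mild base.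

Step 15
Reactants: 19 methyl-substituted cyclohexene epoxide
Product: 20 tertiary alcohol (TBS ether)
Conditions: LiEt3BH, THF, 0 °C → rt
Reagents that add atoms: none
Why: SN2 hydride opening at the primary carbon of the 1,1-disubstituted epoxide turns the spiro CH2 into the methyl group and leaves the carbinol configuration (OH cis to H-8a) unchanged.

Step 16
Reactants: 20 tertiary alcohol (TBS ether)
Product: 21 right-half diol
Conditions: TBAF, THF, rt
Reagents that add atoms: none
Why: Fluoride-induced desilylation should free the primary alcohol without affecting the alkene or the tertiary alcohol.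

Step 17
Reactants: 21 right-half diol
Product: 22 primary iodide
Conditions: PPh3, I2, imidazole, CH2Cl2, 0 °C (I2 added to PPh3/imidazole before the diol)
Reagents that add atoms: iodine II
Why: Appel-type iodination through the alkoxyphosphonium ion should be selective for the primary alcohol, the hindered tertiary alcohol being unreactive and no free iodine being left to add to the alkene.

Step 18
Reactants: 22 primary iodide
Product: 23 phosphonium iodide
Conditions: PPh3, MeCN, reflux
Reagents that add atoms: triphenylphosphine c1ccc(cc1)P(c1ccccc1)c1ccccc1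
Why: SN2 quaternisation of triphenylphosphine by the primary iodide gives the Wittig salt with no stereocentre involved.

Step 19
Reactants: 23 phosphonium iodide; 8 left-half aldehyde
Product: 25 Z-alkene (coupled skeleton), via phosphorus ylide 24 (not isolated)
Conditions: NaHMDS (1.0 equiv per 23), THF, −78 → 0 °C; then 8, −78 °C → rt
Reagents that add atoms: none
Why: Wittig olefination with the non-stabilised ylide should join the halves at the aldehyde carbon faster than enolisation; the expected Z geometry is of no consequence since the alkene is reduced next.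

Step 20
Reactants: 25 Z-alkene
Product: 26 bis-silyl ether of the target
Conditions: 2-nitrobenzenesulfonylhydrazide, Et3N, CH2Cl2, rt
Reagents that add atoms: none
Why: Diimide reduction should reduce the 1,2-disubstituted alkene much faster than the trisubstituted ring alkene and creates no stereocentre.

Step 21
Reactants: 26 bis-silyl ether of the target
Product: 27 target
Conditions: TBAF, THF, 50 °C
Reagents that add atoms: none
Why: Global fluoride desilylation should remove the hindered secondary TBS ether and the tertiary TMS ether without affecting the tertiary alcohols, the alkene or any stereocentre.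

**Compound list**

1 | (2E,6E)-farnesol | CC(C)=CCC/C(C)=C/CC/C(C)=C/CO | starting material
2 | (2E,6E)-farnesyl tert-butyl carbonate | CC(C)=CCC/C(C)=C/CC/C(C)=C/COC(=O)OC(C)(C)C | intermediate
3 | tert-butyl (2E,6S,7S,10S)-6,7:10,11-diepoxy-3,7,11-trimethyldodec-2-en-1-yl carbonate | CC(C)(C)OC(=O)OC/C=C(\C)CC[C@@H]1O[C@@]1(C)CC[C@@H]1OC1(C)C | intermediate
4 | bicyclic epoxonium triflate (oxonium oxygen bonded to C6, C7 and C11, 10-OTBS, farnesane numbering) | CC(C)(C)OC(=O)OC/C=C(\C)CC[C@@H]1[O+]2[C@@]1(C)CC[C@H](O[Si](C)(C)C(C)(C)C)C2(C)C.[O-]S(=O)(=O)C(F)(F)F | intermediate (not isolated)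
5 | TBS-protected tricyclic carbonate (farnesane numbering: C2–C7 bond, O bridging C6 and C11, cyclic carbonate across O1 and O3, 10-OTBS; 2R,3S,6S,7S,10S; trans-fused oxepane–cyclohexane, H-2 and H-6 axial on one face, 3-Me and 7-Me axial on the other) | O=C1OC[C@H]2[C@]3(C)CC[C@H](O[Si](C)(C)C(C)(C)C)C(C)(C)O[C@H]3CC[C@]2(C)O1 | intermediate
6 | TBS-protected bicyclic diol (carbonate of 5 opened to CH2OH and tertiary OH, configuration unchanged) | OC[C@H]1[C@]2(C)CC[C@H](O[Si](C)(C)C(C)(C)C)C(C)(C)O[C@H]2CC[C@]1(C)O | intermediate
7 | β-hydroxy aldehyde (CHO equatorial, tertiary OH free, configuration unchanged) | O=C[C@H]1[C@]2(C)CC[C@H](O[Si](C)(C)C(C)(C)C)C(C)(C)O[C@H]2CC[C@]1(C)O | intermediate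
8 | left-half aldehyde (secondary OTBS, tertiary OTMS) | O=C[C@H]1[C@]2(C)CC[C@H](O[Si](C)(C)C(C)(C)C)C(C)(C)O[C@H]2CC[C@]1(C)O[Si](C)(C)C | intermediate
9 | 3-[(tert-butyldimethylsilyl)oxy]propanal | CC(C)(C)[Si](C)(C)OCCC=O | starting material
10 | 5-[(tert-butyldimethylsilyl)oxy]pent-1-en-3-ol (racemic) | CC(C)(C)[Si](C)(C)OCCC(O)C=C | intermediate
11 | 5-[(tert-butyldimethylsilyl)oxy]pent-1-en-3-one | CC(C)(C)[Si](C)(C)OCCC(=O)C=C | intermediate
12 | (Z)-5-(tert-butyldimethylsilyloxy)-3-(triethylsilyloxy)penta-1,3-diene | C=C/C(O[Si](CC)(CC)CC)=C/CO[Si](C)(C)C(C)(C)C | intermediate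
13 | 4,4-dimethylcyclohex-2-en-1-one | CC1(C)CCC(=O)C=C1 | starting material
14 | (4aR,5R,8aS)-5-[(tert-butyldimethylsilyloxy)methyl]-4,4-dimethyl-6-(triethylsilyloxy)-3,4,4a,5,8,8a-hexahydronaphthalen-1(2H)-one (cis-fused, H-4a/H-5/H-8a all cis) | CC[Si](CC)(CC)OC1=CC[C@H]2[C@@H]([C@@H]1CO[Si](C)(C)C(C)(C)C)C(C)(C)CCC2=O | intermediate
15 | 1-methylene analogue of 14 (ring stereocentres as in 14) | CC[Si](CC)(CC)OC1=CC[C@H]2[C@@H]([C@@H]1CO[Si](C)(C)C(C)(C)C)C(C)(C)CCC2=C | intermediate
16 | lithium enolate of the ring-A ketone (C6–O–Li, C6=C7) | [Li+].[O-]C1=CC[C@H]2[C@@H]([C@@H]1CO[Si](C)(C)C(C)(C)C)C(C)(C)CCC2=C | intermediate (not isolated)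
17 | enol triflate (C6–OTf, C6=C7; 1-methylene; 5-CH2OTBS) | O=S(=O)(OC1=CC[C@H]2[C@@H]([C@@H]1CO[Si](C)(C)C(C)(C)C)C(C)(C)CCC2=C)C(F)(F)F | intermediate
18 | spiro-epoxide of 17 (epoxide oxygen cis to H-8a) | O=S(=O)(OC1=CC[C@H]2[C@@H]([C@@H]1CO[Si](C)(C)C(C)(C)C)C(C)(C)CC[C@@]23CO3)C(F)(F)F | intermediate
19 | 6-methyl spiro-epoxide (C(Me)=CH in ring A) | CC1=CC[C@H]2[C@@H]([C@@H]1CO[Si](C)(C)C(C)(C)C)C(C)(C)CC[C@@]23CO3 | intermediate
20 | tertiary alcohol TBS ether (1-Me, 1-OH cis to H-8a) | CC1=CC[C@H]2[C@@H]([C@@H]1CO[Si](C)(C)C(C)(C)C)C(C)(C)CC[C@]2(C)O | intermediate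
21 | right-half diol (5-CH2OH, tertiary 1-OH) | CC1=CC[C@H]2[C@@H]([C@@H]1CO)C(C)(C)CC[C@]2(C)O | intermediate
22 | primary iodide (5-CH2I) | CC1=CC[C@H]2[C@@H]([C@@H]1CI)C(C)(C)CC[C@]2(C)O | intermediate
23 | phosphonium iodide (5-CH2PPh3+ I−) | CC1=CC[C@H]2[C@@H]([C@@H]1C[P+](c1ccccc1)(c1ccccc1)c1ccccc1)C(C)(C)CC[C@]2(C)O.[I-] | intermediate
24 | phosphorus ylide from 23 | CC1=CC[C@H]2[C@@H]([C@@H]1C=P(c1ccccc1)(c1ccccc1)c1ccccc1)C(C)(C)CC[C@]2(C)O | intermediate (not isolated)
25 | Z-alkene joining the two halves (secondary OTBS, tertiary OTMS on the left half) | CC1=CC[C@H]2[C@@H]([C@@H]1/C=C\[C@H]1[C@]3(C)CC[C@H](O[Si](C)(C)C(C)(C)C)C(C)(C)O[C@H]3CC[C@]1(C)O[Si](C)(C)C)C(C)(C)CC[C@]2(C)O | intermediate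
26 | bis-silyl ether of the target (CH2–CH2 link) | CC1=CC[C@H]2[C@@H]([C@@H]1CC[C@H]1[C@]3(C)CC[C@H](O[Si](C)(C)C(C)(C)C)C(C)(C)O[C@H]3CC[C@]1(C)O[Si](C)(C)C)C(C)(C)CC[C@]2(C)O | intermediate
27 | target | CC1=CC[C@H]2[C@@H]([C@@H]1CC[C@H]1[C@]3(C)CC[C@H](O)C(C)(C)O[C@H]3CC[C@]1(C)O)C(C)(C)CC[C@]2(C)O | target

**Step count and risks**

Total step count: 21. Longest linear sequence: 15 steps (9 → 27, steps 7–21); the left half takes 6 steps (steps 1–6).

Steps most likely to fail:

1. Step 3. What may go wrong: the two epoxides may be activated independently, so that elimination to allylic silyl ethers, hydride shift, or opening at the wrong carbon competes with epoxonium formation and capture by the carbonate-deactivated alkene. Fallback (sets out from 2, comes back at 5): 2 is epoxidised with the same Shi ketone but one equivalent of Oxone, and the 6,7-monoepoxide carbonate F1 is isolated by chromatography from the partially epoxidised mixture. MeAlCl2 (CH2Cl2, −78 °C) then effects a conventional epoxy-olefin cyclisation with carbonate capture to the hydroxy cyclohexane carbonate F2. A second Shi epoxidation of the remaining prenyl-type alkene gives the hydroxy epoxide F3, which is closed by acid-catalysed 7-endo hydroxy-epoxide opening (CSA, CH2Cl2, 0 °C) to the oxepane alcohol F4. Silylation with TBSOTf/2,6-lutidine returns 5.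

2. Step 10. What may go wrong: both bond-forming termini are hindered (substituted diene terminus, enone β-carbon next to the gem-dimethyl group), so the chiral catalyst may give slow turnover, erosion of endo selectivity or low enantioselectivity. Fallback (sets out from 12 and 13, comes back at 14): the cycloaddition is promoted by the achiral mixed Lewis acid AlBr3/AlMe3 (toluene/CH2Cl2, −20 °C), a system suited to hindered silyloxydiene–enone pairs. This gives the racemic endo adduct, that is 14 together with its enantiomer ent-14 F5, and the two are separated by preparative chiral-phase SFC.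

3. Step 19. What may go wrong: addition of the branched ylide to the aldehyde flanked by two quaternary carbons may be slow, allowing enolisation and β-elimination of the silyloxy group. Fallback (sets out from 22 and 8, comes back at 26): 22 is converted with t-BuLi (3 equiv, Et2O, −78 °C) into the alkoxide-organolithium, which adds to 8 to give the secondary carbinol F6 (epimer mixture at the carbinol carbon). Selective acylation of the secondary alcohol with 1,1′-thiocarbonyldiimidazole gives the thiocarbonylimidazolide F7, and Barton–McCombie deoxygenation (Bu3SnH, AIBN, toluene, reflux) gives 26 directly.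

Further compounds
F1 | step 3 | tert-butyl (2E,6S,7S)-6,7-epoxy-3,7,11-trimethyldodeca-2,10-dien-1-yl carbonate | CC(C)(C)OC(=O)OC/C=C(\C)CC[C@@H]1O[C@@]1(C)CCC=C(C)C
F2 | step 3 | hydroxy cyclohexane carbonate (C2–C7 bond, cyclic carbonate across O1 and O3, equatorial 6-OH, 4-methylpent-3-enyl chain on C7) | O=C1OC[C@H]2[C@](C)(CCC=C(C)C)[C@@H](O)CC[C@]2(C)O1
F3 | step 3 | hydroxy epoxide (10S-epoxide of F2) | O=C1OC[C@H]2[C@](C)(CC[C@@H]3OC3(C)C)[C@@H](O)CC[C@]2(C)O1
F4 | step 3 | oxepane alcohol (5 without the TBS group) | O=C1OC[C@H]2[C@]3(C)CC[C@H](O)C(C)(C)O[C@H]3CC[C@]2(C)O1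
F5 | step 10 | ent-14, the (4aS,5S,8aR) enantiomer of adduct 14 | CC[Si](CC)(CC)OC1=CC[C@@H]2[C@H]([C@H]1CO[Si](C)(C)C(C)(C)C)C(C)(C)CCC2=O
F6 | step 19 | secondary carbinol from organolithium addition to 8 (epimer mixture at the carbinol carbon) | CC1=CC[C@H]2[C@@H]([C@@H]1CC(O)[C@H]1[C@]3(C)CC[C@H](O[Si](C)(C)C(C)(C)C)C(C)(C)O[C@H]3CC[C@]1(C)O[Si](C)(C)C)C(C)(C)CC[C@]2(C)O
F7 | step 19 | thiocarbonylimidazolide of F6 | CC1=CC[C@H]2[C@@H]([C@@H]1CC(OC(=S)n1ccnc1)[C@H]1[C@]3(C)CC[C@H](O[Si](C)(C)C(C)(C)C)C(C)(C)O[C@H]3CC[C@]1(C)O[Si](C)(C)C)C(C)(C)CC[C@]2(C)O
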